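**Retrosynthetic overview**

1. Last step: Rubottom oxidation of a C8-siloxy 7(11),8-diene gives the 9α-hydroxyl, the C8 ketone and the conjugated isopropylidene together; the trienoate ester is already in place, so no protecting group is used.
2. Key step: rings A and B form together (bonds C5–C10 and C6–C7) in an intramolecular Diels–Alder reaction of a 2-siloxy vinylallene with a tethered isopropenyl group. The allene terminus becomes the isopropylidene; C5 and C10 are set from C3/C4.
3. The vinylallene is made in the same flask from an enynone (Me2CuLi 1,4-addition, O-silylation); the enynone comes from a Weinreb amide and prop-1-ynylmagnesium bromide.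
4. C3/C4 (syn) come from a catalytic asymmetric (Z)-2-methylcrotylboration of an aldehyde made by cross-metathesis of pent-4-enal with N-methoxy-N-methylacrylamide; acylation with the side-chain acid follows.
5. Side-chain acid: vinylogous Horner–Wadsworth–Emmons reaction of (E)-non-3-en-2-one, then saponification.

Assumption: eremophilane numbering (C1–C15) is used for the bicycle; β is the face of the C5 methyl group, α the opposite face.
Assumption: (S)-TRIP is taken as the catalyst enantiomer that sends the boronate to the Si face of the aldehyde; if the sense proves opposite, the mirror-image acid is used.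

**Step 1**
Reactants: 1 (E)-non-3-en-2-one; 2 triethyl 4-phosphonocrotonate
Product: 4 ethyl (2E,4E,6E)-5-methyldodeca-2,4,6-trienoate, via lithiated phosphonate 3 (not isolated)
Conditions: LiN(SiMe3)2, THF, −78 °C; then 1, −78 → 23 °C; chromatography
Reagents that add atoms: none
Why: vinylogous Horner–Wadsworth–Emmons olefination of the methyl ketone keeps the 2E and 6E bonds and gives the new 4E bond as the major isomer (expected about 4:1), the 4Z isomer being removed here or by crystallisation of acid 6.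

**Step 2**
Reactants: 4 ethyl (2E,4E,6E)-5-methyldodeca-2,4,6-trienoate
Product: 6 (2E,4E,6E)-5-methyldodeca-2,4,6-trienoic acid, via lithium carboxylate 5 (not isolated)
Conditions: LiOH·H2O, THF/MeOH/H2O, 23 °C; then 1 M HCl
Reagents that add atoms: lithium hydroxide, [Li+].[OH-]
Why: saponification (acyl–oxygen cleavage by hydroxide) leaves the triene geometry untouched, and crystallisation of the acid raises the all-E purity.

**Step 3**
Reactants: 7 (Z)-2-bromobut-2-ene; 8 2-(chloromethyl)-4,4,5,5-tetramethyl-1,3,2-dioxaborolane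
Product: 11 4,4,5,5-tetramethyl-2-[(Z)-2-methylbut-2-en-1-yl]-1,3,2-dioxaborolane, via (E)-but-2-en-2-yllithium 9 (not isolated), via boron ate complex 10 (not isolated)
Conditions: t-BuLi (2 equiv), THF/Et2O, −78 °C; then 8, −78 → 23 °C
Reagents that add atoms: none
Why: lithium–bromine exchange and the 1,2-shift of the alkenyl group from boron to carbon with loss of chloride (Matteson homologation) both retain the alkene geometry, so the γ-methyl ends cis to CH2B.

**Step 4**
Reactants: 12 pent-4-enal; 13 N-methoxy-N-methylprop-2-enamide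
Product: 14 (2E)-N-methoxy-N-methyl-6-oxohex-2-enamide
Conditions: second-generation Hoveyda–Grubbs catalyst RuCl2(H2IMes)(=CH-C6H4-2-OiPr) (2 mol%), 13 (2.5 equiv), CH2Cl2, 40 °C
Reagents that add atoms: none
Why: olefin cross-metathesis of a terminal alkene with an electron-poor acrylamide gives the hetero-coupled product with the favoured E geometry, and the aldehyde is tolerated.

**Step 5**
Reactants: 14 (2E)-N-methoxy-N-methyl-6-oxohex-2-enamide; 11 4,4,5,5-tetramethyl-2-[(Z)-2-methylbut-2-en-1-yl]-1,3,2-dioxaborolane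
Product: 16 (2E,6R,7R)-6-hydroxy-N-methoxy-N,7,8-trimethylnona-2,8-dienamide, via pinacol borate ester 15 (not isolated)
Conditions: 11 (1.3 equiv), (S)-TRIP phosphoric acid (5 mol%), 4 Å sieves, toluene, −30 °C; aq NaHCO3
Reagents that add atoms: none
Why: chiral-phosphoric-acid-catalysed allylboration through a closed chair (Zimmerman–Traxler) transition state, in which the (Z)-γ-methyl sits axial and gives the syn C6/C7 pair while the catalyst directs attack to the aldehyde Si face (6R,7R); only the aldehyde reacts, the Weinreb enamide is inert.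

**Step 6**
Reactants: 16 (2E,6R,7R)-6-hydroxy-N-methoxy-N,7,8-trimethylnona-2,8-dienamide; 6 (2E,4E,6E)-5-methyldodeca-2,4,6-trienoic acid
Product: 18 (3R,4R,7E)-9-[methoxy(methyl)amino]-2,3-dimethyl-9-oxonona-1,7-dien-4-yl (2E,4E,6E)-5-methyldodeca-2,4,6-trienoate, via O-acylisourea 17 (not isolated)
Conditions: EDC·HCl, DMAP (0.3 equiv), CH2Cl2, 0 → 23 °C
Reagents that add atoms: none
Why: Steglich esterification acylates the only hydroxyl group without touching either stereocentre.

**Step 7**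
Reactants: 18 (3R,4R,7E)-9-[methoxy(methyl)amino]-2,3-dimethyl-9-oxonona-1,7-dien-4-yl (2E,4E,6E)-5-methyldodeca-2,4,6-trienoate; 19 prop-1-ynylmagnesium bromide
Product: 21 (3R,4R,7E)-2,3-dimethyl-9-oxododeca-1,7-dien-10-yn-4-yl (2E,4E,6E)-5-methyldodeca-2,4,6-trienoate, via magnesium chelate adduct 20 (not isolated)
Conditions: MeC≡CMgBr (1.3 equiv), THF, −40 → 0 °C; then 0.5 M HCl, 0 °C
Reagents that add atoms: none
Why: Weinreb ketone synthesis, in which the chelated tetrahedral adduct stops over-addition and the alkynyl Grignard reagent attacks the N-methoxy amide much faster than the hindered, conjugated secondary ester.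

**Step 8**
Reactants: 21 (3R,4R,7E)-2,3-dimethyl-9-oxododeca-1,7-dien-10-yn-4-yl (2E,4E,6E)-5-methyldodeca-2,4,6-trienoate
Product: 24 3α-[(2E,4E,6E)-5-methyldodeca-2,4,6-trienoyloxy]-8-(triethylsilyloxy)-10αH-eremophila-7(11),8-diene, via lithium allenolate 22 (not isolated), via triethylsiloxy vinylallene 23 (not isolated)
Conditions: Me2CuLi (1.1 equiv, from CuI + 2 MeLi), Et2O/THF, −78 °C; Et3SiCl, Et3N, −78 → 0 °C; filter (Celite, Ar); toluene, BHT, 100 °C
Reagents that add atoms: lithium dimethylcuprate, [Li+].C[Cu-]C; chlorotriethylsilane, CC[Si](Cl)(CC)CC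
Why: Proposed new method: Me2CuLi adds 1,4 to the ynone (faster than to the enone or the trienoate at −78 °C) to give allenolate 22, O-silylation gives the electron-rich 2-siloxy vinylallene 23, and its C7=C8–C9=C10 diene adds to the tethered isopropenyl group (bonds C6–C7 and C5–C10, both rings closed at once) through the trans-fused, tether-exo chair transition state that keeps the C3 ester and C4 methyl equatorial (the other chair would put the C3 ester 1,3-diaxial to the C5 methyl), so that the C5 methyl ends cis to the C4 methyl and H-10 trans to the C5 methyl while the allene terminus becomes the 7(11)-isopropylidene; the closest known reaction types are cuprate 1,4-addition to ynones with O-silylation of the allenolate and the intramolecular Diels–Alder reaction of siloxy vinylallenes with unactivated alkenes.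

**Step 9**
Reactants: 24 3α-[(2E,4E,6E)-5-methyldodeca-2,4,6-trienoyloxy]-8-(triethylsilyloxy)-10αH-eremophila-7(11),8-diene
Product: 27 (1S,4aR,5R,6R,8aR)-1-hydroxy-4a,5-dimethyl-2-oxo-3-(propan-2-ylidene)decahydronaphthalen-6-yl (2E,4E,6E)-5-methyldodeca-2,4,6-trienoate (CNP0211657.1), via silyloxy epoxide 25 (not isolated), via 9α-triethylsilyloxy ketone 26 (not isolated)
Conditions: mCPBA (1.05 equiv), NaHCO3, CH2Cl2, −20 °C; then Et3N·3HF, THF, 0 °C
Reagents that add atoms: 3-chloroperoxybenzoic acid, OOC(=O)c1cccc(Cl)c1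
Why: Rubottom oxidation, in which the peracid epoxidises the most electron-rich alkene (the C8=C9 silyl enol ether) from the α face opposite the axial C5 methyl, and ring opening with silyl shift followed by fluoride gives the equatorial 9α-hydroxy 8-ketone (9S) conjugated with the isopropylidene, the electron-poor trienoate being left alone.

**Compound list**

1 | (E)-non-3-en-2-one | CCCCC/C=C/C(C)=O | starting material
2 | triethyl 4-phosphonocrotonate, ethyl (E)-4-(diethoxyphosphoryl)but-2-enoate | CCOC(=O)/C=C/CP(=O)(OCC)OCC | starting material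
3 | lithiated phosphonate (lithium salt of the carbanion of 2) | [Li+].CCOC(=O)/C=C/[CH-]P(=O)(OCC)OCC | intermediate
4 | ethyl (2E,4E,6E)-5-methyldodeca-2,4,6-trienoate | CCCCC/C=C/C(C)=C/C=C/C(=O)OCC | intermediate
5 | lithium (2E,4E,6E)-5-methyldodeca-2,4,6-trienoate | [Li+].CCCCC/C=C/C(C)=C/C=C/C(=O)[O-] | intermediate
6 | (2E,4E,6E)-5-methyldodeca-2,4,6-trienoic acid | CCCCC/C=C/C(C)=C/C=C/C(=O)O | intermediate
7 | (Z)-2-bromobut-2-ene (methyl groups trans) | C/C=C(/C)Br | starting material
8 | 2-(chloromethyl)-4,4,5,5-tetramethyl-1,3,2-dioxaborolane | ClCB1OC(C)(C)C(C)(C)O1 | starting material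
9 | (E)-but-2-en-2-yllithium (methyl groups trans) | C/C=C(/C)[Li] | intermediate
10 | lithium (E)-but-2-en-2-yl(chloromethyl)pinacolatoborate | [Li+].C/C=C(/C)[B-]1(CCl)OC(C)(C)C(C)(C)O1 | intermediate
11 | 4,4,5,5-tetramethyl-2-[(Z)-2-methylbut-2-en-1-yl]-1,3,2-dioxaborolane | C/C=C(/C)CB1OC(C)(C)C(C)(C)O1 | intermediate
12 | pent-4-enal | C=CCCC=O | starting material
13 | N-methoxy-N-methylprop-2-enamide | C=CC(=O)N(C)OC | starting material
14 | (2E)-N-methoxy-N-methyl-6-oxohex-2-enamide | O=CCC/C=C/C(=O)N(C)OC | intermediate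
15 | (2E,6R,7R)-N-methoxy-N,7,8-trimethyl-6-[(4,4,5,5-tetramethyl-1,3,2-dioxaborolan-2-yl)oxy]nona-2,8-dienamide | C=C(C)[C@@H](C)[C@H](OB1OC(C)(C)C(C)(C)O1)CC/C=C/C(=O)N(C)OC | intermediate
16 | (2E,6R,7R)-6-hydroxy-N-methoxy-N,7,8-trimethylnona-2,8-dienamide | C=C(C)[C@@H](C)[C@H](O)CC/C=C/C(=O)N(C)OC | intermediate
17 | O-acylisourea from 6 and EDC | CCCCC/C=C/C(C)=C/C=C/C(=O)OC(=NCC)NCCCN(C)C | intermediate
18 | (3R,4R,7E)-9-[methoxy(methyl)amino]-2,3-dimethyl-9-oxonona-1,7-dien-4-yl (2E,4E,6E)-5-methyldodeca-2,4,6-trienoate | CCCCC/C=C/C(C)=C/C=C/C(=O)O[C@H](CC/C=C/C(=O)N(C)OC)[C@H](C)C(C)=C | intermediate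
19 | prop-1-ynylmagnesium bromide | CC#C[Mg]Br | starting material
20 | bromomagnesium alkoxide of the tetrahedral adduct of 18 and 19 | CCCCC/C=C/C(C)=C/C=C/C(=O)O[C@H](CC/C=C/C(O[Mg]Br)(C#CC)N(C)OC)[C@H](C)C(C)=C | intermediate
21 | (3R,4R,7E)-2,3-dimethyl-9-oxododeca-1,7-dien-10-yn-4-yl (2E,4E,6E)-5-methyldodeca-2,4,6-trienoate | CCCCC/C=C/C(C)=C/C=C/C(=O)O[C@H](CC/C=C/C(=O)C#CC)[C@H](C)C(C)=C | intermediate
22 | lithium allenolate from 1,4-addition of methyl to the ynone of 21 | CCCCC/C=C/C(C)=C/C=C/C(=O)O[C@H](CC/C=C/C(O[Li])=C=C(C)C)[C@H](C)C(C)=C | intermediate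
23 | (3R,4R,7E)-2,3,11-trimethyl-9-(triethylsilyloxy)dodeca-1,7,9,10-tetraen-4-yl (2E,4E,6E)-5-methyldodeca-2,4,6-trienoate | CCCCC/C=C/C(C)=C/C=C/C(=O)O[C@H](CC/C=C/C(O[Si](CC)(CC)CC)=C=C(C)C)[C@H](C)C(C)=C | intermediate
24 | 3α-[(2E,4E,6E)-5-methyldodeca-2,4,6-trienoyloxy]-8-(triethylsilyloxy)-10αH-eremophila-7(11),8-diene (4β,5β-dimethyl, trans-fused) | CCCCC/C=C/C(C)=C/C=C/C(=O)O[C@@H]1CC[C@H]2C=C(O[Si](CC)(CC)CC)C(=C(C)C)C[C@]2(C)[C@H]1C | intermediate
25 | 8α,9α-epoxy-8β-(triethylsilyloxy)-10αH-eremophil-7(11)-en-3α-yl (2E,4E,6E)-5-methyldodeca-2,4,6-trienoate | CCCCC/C=C/C(C)=C/C=C/C(=O)O[C@@H]1CC[C@H]2[C@@H]3O[C@]3(O[Si](CC)(CC)CC)C(=C(C)C)C[C@]2(C)[C@H]1C | intermediate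
26 | 8-oxo-9α-(triethylsilyloxy)-10αH-eremophil-7(11)-en-3α-yl (2E,4E,6E)-5-methyldodeca-2,4,6-trienoate | CCCCC/C=C/C(C)=C/C=C/C(=O)O[C@@H]1CC[C@H]2[C@H](O[Si](CC)(CC)CC)C(=O)C(=C(C)C)C[C@]2(C)[C@H]1C | intermediate
27 | (1S,4aR,5R,6R,8aR)-1-hydroxy-4a,5-dimethyl-2-oxo-3-(propan-2-ylidene)decahydronaphthalen-6-yl (2E,4E,6E)-5-methyldodeca-2,4,6-trienoate; 3α-acyloxy-9α-hydroxy-10αH-eremophil-7(11)-en-8-one; eremophilane (3R,4R,5R,9S,10R) | CCCCC/C=C/C(C)=C/C=C/C(=O)O[C@@H]1CC[C@H]2[C@H](O)C(=O)C(=C(C)C)C[C@]2(C)[C@H]1C | target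

**Step count**

Total: 9 steps. Longest linear sequence: 6 steps (steps 4–9 from pent-4-enal 12; the acid branch through steps 1, 2 and 6–9 is equally long).

**Three steps most likely to fail**

Step 8 (key step). The main uncertainties are the ring-fusion ratio (trans against cis at C10, which cannot be corrected later), the behaviour of the cuprate next to the trienoate, and the survival of the siloxy allene. The fallback gives up the allene and brings in the isopropylidene after the cycloaddition. It sets out from 16 and comes back to the route at 26. MeMgBr (2.5 equiv, THF, −20 °C) turns the Weinreb amide into (3E,7R,8R)-7-hydroxy-8,9-dimethyldeca-3,9-dien-2-one F1, which is used at once. Esterification with 6 (EDC, DMAP, 0 °C) gives (3R,4R,7E)-2,3-dimethyl-9-oxodeca-1,7-dien-4-yl (2E,4E,6E)-5-methyldodeca-2,4,6-trienoate F2. Et3SiOTf and Et3N (CH2Cl2, −78 °C) give the 2-siloxy diene (3R,4R,7E)-2,3-dimethyl-9-(triethylsilyloxy)deca-1,7,9-trien-4-yl trienoate F3. Heating (toluene, BHT, 170 °C, sealed tube) closes both rings in a plain intramolecular Diels–Alder reaction to 8-(triethylsilyloxy)-10αH-eremophil-8-en-3α-yl trienoate F4. mCPBA with NaHCO3 and no fluoride work-up gives 8-oxo-9α-(triethylsilyloxy)-10αH-eremophilan-3α-yl trienoate F5. LiN(SiMe3)2 (THF, −78 °C) enolises away from the silyloxy carbon and acetone gives the C7 aldol adduct 11-hydroxy-8-oxo-9α-(triethylsilyloxy)-10αH-eremophilan-3α-yl trienoate F6. Burgess reagent and then DBU dehydrate F6 to the conjugated isopropylidene ketone, which is 26; Et3N·3HF then gives 27 as in step 9.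

Step 5. The enantioselectivity and syn selectivity of the acid-catalysed allylboration with an unbranched aliphatic aldehyde and a trisubstituted (Z)-boronate are not assured. The fallback makes the anti alcohol by another carbon–carbon bond-forming method and corrects C6 by inversion. It sets out from 14 and comes back at 18. A catalytic enantioselective Nozaki–Hiyama–Kishi reaction of 14 with (E)-1-bromo-2-methylbut-2-ene (CrCl2 10 mol%, chiral carbazole bis(oxazoline) ligand, Mn powder, Me3SiCl, THF) is anti-selective through the chair transition state of the allylchromium species and gives (2E,6S,7R)-6-hydroxy-N-methoxy-N,7,8-trimethylnona-2,8-dienamide F7. Mitsunobu esterification with 6 (PPh3, DIAD, toluene, 0 °C) inverts C6 and gives 18 directly.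

Step 7. The Grignard reagent may attack the trienoate ester. The fallback reverses the order so that no ester is present when the Grignard reagent is used. It sets out from 16 and comes back at 21. Compound 16 and 19 (2.5 equiv, THF, −20 → 0 °C, HCl quench at 0 °C) give (5E,9R,10R)-9-hydroxy-10,11-dimethyldodeca-5,11-dien-2-yn-4-one F8, which is used at once because base can close it to a tetrahydrofuran by oxa-Michael addition. Acid 6 and 1-chloro-N,N,2-trimethylprop-1-en-1-amine (CH2Cl2, 0 °C) give (2E,4E,6E)-5-methyldodeca-2,4,6-trienoyl chloride F9, which acylates F8 (pyridine, CH2Cl2, −20 °C) to give 21.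

**Further compounds**

F1 | step 8 | (3E,7R,8R)-7-hydroxy-8,9-dimethyldeca-3,9-dien-2-one | CC(=O)/C=C/CC[C@@H](O)[C@H](C)C(C)=C
F2 | step 8 | (3R,4R,7E)-2,3-dimethyl-9-oxodeca-1,7-dien-4-yl (2E,4E,6E)-5-methyldodeca-2,4,6-trienoate | CCCCC/C=C/C(C)=C/C=C/C(=O)O[C@H](CC/C=C/C(C)=O)[C@H](C)C(C)=C
F3 | step 8 | (3R,4R,7E)-2,3-dimethyl-9-(triethylsilyloxy)deca-1,7,9-trien-4-yl (2E,4E,6E)-5-methyldodeca-2,4,6-trienoate | CCCCC/C=C/C(C)=C/C=C/C(=O)O[C@H](CC/C=C/C(=C)O[Si](CC)(CC)CC)[C@H](C)C(C)=C
F4 | step 8 | 8-(triethylsilyloxy)-10αH-eremophil-8-en-3α-yl (2E,4E,6E)-5-methyldodeca-2,4,6-trienoate | CCCCC/C=C/C(C)=C/C=C/C(=O)O[C@@H]1CC[C@H]2C=C(O[Si](CC)(CC)CC)CC[C@]2(C)[C@H]1C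
F5 | step 8 | 8-oxo-9α-(triethylsilyloxy)-10αH-eremophilan-3α-yl (2E,4E,6E)-5-methyldodeca-2,4,6-trienoate | CCCCC/C=C/C(C)=C/C=C/C(=O)O[C@@H]1CC[C@H]2[C@H](O[Si](CC)(CC)CC)C(=O)CC[C@]2(C)[C@H]1C
F6 | step 8 | 11-hydroxy-8-oxo-9α-(triethylsilyloxy)-10αH-eremophilan-3α-yl (2E,4E,6E)-5-methyldodeca-2,4,6-trienoate (C7 epimers) | CCCCC/C=C/C(C)=C/C=C/C(=O)O[C@@H]1CC[C@H]2[C@H](O[Si](CC)(CC)CC)C(=O)C(C(C)(C)O)C[C@]2(C)[C@H]1C
F7 | step 5 | (2E,6S,7R)-6-hydroxy-N-methoxy-N,7,8-trimethylnona-2,8-dienamide | C=C(C)[C@@H](C)[C@@H](O)CC/C=C/C(=O)N(C)OC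
F8 | step 7 | (5E,9R,10R)-9-hydroxy-10,11-dimethyldodeca-5,11-dien-2-yn-4-one | CC#CC(=O)/C=C/CC[C@@H](O)[C@H](C)C(C)=C
F9 | step 7 | (2E,4E,6E)-5-methyldodeca-2,4,6-trienoyl chloride | CCCCC/C=C/C(C)=C/C=C/C(Cl)=O
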